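Of the two ways J can leave this flask, the L route to G starts 9.12 times faster than the route to J.D, and we ask how long that lead lasts.

J 0.10 M; E 3.4 mM (held); L 5.7 mM; time 3.0 min

* how much G and L.G together there is at 3.0 min, in percent of the J charged
* the change that raises the amount of G and L.G together at 3.0 min, in percent of the J charged most ("none" if none brings more than 2 percentage points) (Sunday's / Wednesday's / Tuesday's / none)
* amount of G and L.G together at 3.0 min, in percent of the J charged, after Wednesday's

- Sunday's: doubling the transfer coefficient of step 1, all else as stated
- Wednesday's: doubling the amount of L, all else as stated
- Tuesday's: doubling the saturation concentration of E, all else as stated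

- G is meant together with its L.G
- at the start none of D is dissolved
- run time (flask): 3.0 min

    E ⇌ D, rate k1*(csat - [D]) (k1 = 0.99 s⁻¹, csat = 3.4 mM)
    J + D + L → L + G (k2 = 3200 M⁻² s⁻¹)
    L + G ⇌ L.G (K3 = 44 M⁻¹, k3 = 2.2 M⁻¹ s⁻¹)
    J + D → J.D (k4 = 2.0 M⁻¹ s⁻¹)

First, can the amount coming from E fall short of the charge? Dissolving can deliver up to 606 % of the J charged by the asked time into a solution kept empty, more than the charge, so we treat J as the limiting reagent and ask where it goes.

Both routes use one J and one D, so these cancel from the ratio of the two rates, which is k2 times free L over k4, a selectivity factor. But G binds L, and the J charge is larger than the L charge. Taking that binding at equilibrium, free L is the L charge divided by one plus 4.40 times y, the fraction of the J charge turned to G. Adding up the falling share over a J charge fully turned over gives 77.2 %, our end split: the fraction of J that ends as G when L is shared with G in this way.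

Does J get that far? If we take D at saturation and L as bound as y of one makes it, J has a half-life of 0.632 min, shorter than the run, so we expect nearly all of it turned over, and we commit to the end split for the flask.

Doubling L doubles the starting factor and leaves the binding number, which gives 86.3 %, a gain of 9.1 percentage points. The constants of dissolving enter neither figure, so in our reckoning Sunday's and Tuesday's leave the split as it is, and we choose Wednesday's.

The forecast gives 76.5 %, names Wednesday's and gives 87 % after it, holding that “doubling L improves that split and adds about ten”. Its first figure lies below ours and its last above ours.

The flask gives 78.5 %, and Wednesday's is best, reaching 88.7 %: it gains 10 points, against 0.94 points for Sunday's and 3 points for Tuesday's.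

At 3.00 min this flask still holds 2.1 % of its J. At our end split the factor has sunk to 2.07, so late J goes to G with a share of 67.5 %, and the J left is worth 1.4 points; at 30.0 min this flask stands at 80.0 %.

In the neighbour flask charged with 0.040 M of J, the factor starts at the same 9.12 but the binding number falls to 1.76, so the end split reads 84.0 %. That neighbour flask gives 86.2 %.

The constants used here are invented; the run is a simulation.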